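**Assumptions (one line each):**
- 1-Bromo-3,5-bis(benzyloxy)benzene and Jacobsen's Co(salen) catalyst are purchasable.
- Electrophilic halogenation of a 5-alkyl-1,3-bis(benzyloxy)benzene occurs ortho to the alkyl group and ortho to one OBn, as it does for 3,5-dimethoxytoluene.

## Retrosynthetic overview
1. Global hydrogenolysis of five benzyl ethers from pentabenzyl ester **9** gives integracin B (**10**).
2. The first disconnection is the aryl–C(=O) bond, not the O–C(=O) bond. Pd-catalysed alkoxycarbonylation of aryl iodide **8** with enantiopure alcohol **6** makes the hindered 2,6-disubstituted benzoate without ever forming or activating a resorcylic acid.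
3. Both halves come from one building block: **6** is the alcohol partner, and its O-benzyl ether, regioselectively iodinated, is the aryl partner **8**.
4. **6** is built from (R)-1,2-epoxypentane (**2**, by hydrolytic kinetic resolution) and the Grignard reagent of 1-(6-bromohexyl)-3,5-bis(benzyloxy)benzene (**5**, by hydroboration/Suzuki).
5. No rings are formed. Both arenes come from the commercial aryl bromide **3**. Both stereocentres derive from the single HKR-derived epoxide and are never touched again.

## Route

**Step 1**
Reactants: 1 (±)-1,2-epoxypentane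
Product: 2 (R)-1,2-epoxypentane
Conditions: (R,R)-Co(III)(salen)OAc (0.5 mol%), H2O (0.55 equiv), THF (minimal), 0 °C to rt, 18 h; distil the epoxide from the diol
Reagents that add atoms: none (the water ends up in the diol by-product)
Why: Jacobsen hydrolytic kinetic resolution opens the (S)-epoxide selectively and leaves (R)-epoxide in >99% ee, setting both future carbinol centres. I take the (R,R)-catalyst to leave the (R)-alkyl epoxide, by analogy with propylene oxide, and this is checked by optical rotation; if the opposite epoxide is recovered, use (S,S)-catalyst.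

**Step 2**
Reactants: 4 6-bromo-1-hexene; 3 1-bromo-3,5-bis(benzyloxy)benzene
Product: 5 1-(6-bromohexyl)-3,5-bis(benzyloxy)benzene
Conditions: (i) 4 + 9-BBN-H (1.05 equiv), THF, rt, 2 h; (ii) add 3 (0.9 equiv), PdCl2(dppf) (3 mol%), 3 M aq. K3PO4, THF, 60 °C, 12 h
Reagents that add atoms: none (boron is lost; only H is added across the alkene)
Why: Terminal-alkene hydroboration gives a primary B-alkyl-9-BBN that undergoes B-alkyl Suzuki–Miyaura coupling with the aryl bromide, which reacts much faster than the alkyl bromide. No stereocentre is formed.

**Step 3**
Reactants: 5 1-(6-bromohexyl)-3,5-bis(benzyloxy)benzene; 2 (R)-1,2-epoxypentane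
Product: 6 (R)-11-[3,5-bis(benzyloxy)phenyl]undecan-4-ol
Conditions: Mg turnings (1.5 equiv), THF, reflux, 1 h, to give the Grignard reagent; then CuI (10 mol%), add 2 (0.8 equiv vs. Grignard), –20 °C to 0 °C, 3 h; aq. NH4Cl
Reagents that add atoms: none (Mg and Cu are not retained)
Why: Cu-catalysed Grignard opening of a terminal epoxide attacks the unhindered CH2 terminus and leaves the C–O stereocentre untouched, so (R)-epoxide gives the (R)-carbinol with the chain now longer by seven carbons (Ar–(CH2)7–CH(OH)–Pr).

**Step 4**
Reactants: 6
Product: 7 1,3-bis(benzyloxy)-5-[(8R)-8-(benzyloxy)undecyl]benzene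
Conditions: NaH (1.5 equiv), BnBr (1.3 equiv), TBAI (5 mol%), THF/DMF (4:1), 0 °C to rt, 6 h
Reagents that add atoms: benzyl bromide, BrCc1ccccc1
Why: Williamson etherification masks the secondary alcohol for the carbonylation and allows a single final hydrogenolysis. The stereocentre has no acidic α-proton and is not affected.

**Step 5**
Reactants: 7
Product: 8 1,5-bis(benzyloxy)-2-iodo-3-[(8R)-8-(benzyloxy)undecyl]benzene, i.e. the aryl iodide flanked by the alkyl chain and one OBn
Conditions: NIS (1.05 equiv), cat. TFA, MeCN, 0 °C to rt, 3 h, dark
Reagents that add atoms: N-iodosuccinimide, O=C1CCC(=O)N1I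
Why: Electrophilic aromatic iodination of the resorcinol diether occurs at C-4/C-6, which is ortho to the alkyl chain, ortho to one OBn and para to the other. The position between the two OBn groups is hindered, and this puts the iodine exactly where the carboxyl must go.

**Step 6**
Reactants: 8 aryl iodide; 6 (R)-alcohol (1.5 equiv)
Product: 9 pentabenzyl integracin B (ester)
Conditions: Pd(OAc)2 (5 mol%), Xantphos (7.5 mol%), Et3N (3 equiv), CO (10 atm), toluene, 110 °C, 24 h
Reagents that add atoms: carbon monoxide, [C-]#[O+]
Why: Pd-catalysed alkoxycarbonylation (oxidative addition, CO insertion, alcoholysis) forms the hindered ester, and the alcohol's C–O bond is never cleaved, so the (R)-ester centre is retained. This key step is the main risk: a 2,6-disubstituted electron-rich aryl iodide combined with a secondary alcohol.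

**Step 7**
Reactants: 9
Product: 10 integracin B
Conditions: H2 (1 atm), 20% Pd(OH)2/C (20 wt%), EtOAc/EtOH 1:1, rt, 16 h
Reagents that add atoms: none (only H is added)
Why: Hydrogenolysis cleaves the benzyl–O bonds of four aryl ethers and one alkyl ether and leaves the aryl ester, the arenes and both carbinol stereocentres intact, with no alkene or alkyne present to interfere.

## Compound list
1 | (±)-1,2-epoxypentane | CCCC1CO1 | starting material
2 | (R)-1,2-epoxypentane | CCC[C@@H]1CO1 | intermediate
3 | 1-bromo-3,5-bis(benzyloxy)benzene | Brc1cc(OCc2ccccc2)cc(OCc2ccccc2)c1 | starting material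
4 | 6-bromo-1-hexene | C=CCCCCBr | starting material
5 | 1-(6-bromohexyl)-3,5-bis(benzyloxy)benzene | BrCCCCCCc1cc(OCc2ccccc2)cc(OCc2ccccc2)c1 | intermediate
6 | (R)-11-[3,5-bis(benzyloxy)phenyl]undecan-4-ol | CCC[C@@H](O)CCCCCCCc1cc(OCc2ccccc2)cc(OCc2ccccc2)c1 | intermediate
7 | 1,3-bis(benzyloxy)-5-[(8R)-8-(benzyloxy)undecyl]benzene | CCC[C@@H](OCc1ccccc1)CCCCCCCc1cc(OCc2ccccc2)cc(OCc2ccccc2)c1 | intermediate
8 | aryl iodide: 2-iodo-3,5-bis(benzyloxy)-1-[(8R)-8-(benzyloxy)undecyl]benzene | CCC[C@@H](OCc1ccccc1)CCCCCCCc1cc(OCc2ccccc2)cc(OCc2ccccc2)c1I | intermediate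
9 | pentabenzyl integracin B | CCC[C@@H](OCc1ccccc1)CCCCCCCc1cc(OCc2ccccc2)cc(OCc2ccccc2)c1C(=O)O[C@H](CCC)CCCCCCCc1cc(OCc2ccccc2)cc(OCc2ccccc2)c1 | intermediate
10 | integracin B | CCC[C@@H](O)CCCCCCCc1cc(O)cc(O)c1C(=O)O[C@H](CCC)CCCCCCCc1cc(O)cc(O)c1 | target

## Totals
Total steps: 7. Longest linear sequence: 6 (HKR or the Suzuki step, then Grignard/epoxide opening, benzylation, iodination, carbonylation, hydrogenolysis).

## Three steps most likely to fail
1. **Step 6 (carbonylative esterification).** The hindered, electron-rich aryl iodide and the secondary alcohol may give hydrodeiodination or low conversion.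
   - Fallback: change the approach by converting 8 to the aryl Grignard (iPrMgCl·LiCl, –20 °C), quenching with CO2 to give the benzoic acid, then coupling with 6 via the acid chloride or a Yamaguchi-type esterification.
2. **Step 5 (regioselective iodination).** Mixtures of the C-2 and C-4 (between the OBn groups) isomers, or diiodination, are possible.
   - Fallback: change the approach by Vilsmeier–Haack formylation of 7 at the same ortho-to-alkyl position, then Pinnick oxidation to the acid and esterification with 6, replacing the Pd step.
3. **Step 2 (B-alkyl Suzuki with the bromohexyl-9-BBN).** Competing oxidative addition at the alkyl bromide or borane decomposition could lower the yield.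
   - Fallback: reverse the order by opening 2 with 5-hexenylmagnesium bromide (Cu cat.) to give (R)-undec-10-en-4-ol, protect it as the TBS ether, then do hydroboration/Suzuki with 3 and remove the TBS group, giving 6 without an alkyl halide in the coupling.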